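Readings and results were computed from invented constants.

The slowness of the north-west run is where I start.

| setting | north-west | south-west | zeta | beta |
|---|---|---|---|---|
| electrophile | 0.75 M | 0.25 M | 0.50 M | 0.50 M |
| nucleophile | 1.1 equiv | 1.1 equiv | 1.10 equiv | 2.20 equiv |
| gas | 200 mM (held) | 200 mM (held) | 200 mM (held) | 200 mM (held) |
| remark | run made earlier | run made earlier |  |  |
| time |  |  | 80 min | 80 min |

| run | time / min | electrophile / % | product / % |
|---|---|---|---|
| north-west | 5.00 | 86 | 14 |
| north-west | 10.0 | 77 | 20 |
| north-west | 15.0 | 74 | 23 |
| north-west | 20.0 | 71 | 29 |
| north-west | 25.0 | 69 | 31 |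
| north-west | 30.0 | 66 | 35 |
| south-west | 2.50 | 98 | 2 |
| south-west | 4.00 | 95 | 6 |
| south-west | 6.00 | 94 | 5 |
| south-west | 10.0 | 93 | 9 |
| south-west | 15.0 | 88 | 11 |
| south-west | 30.0 | 86 | 20 |

(each reading ± 1.5 percentage points)

* part of the electrophile that has reacted at the end, zeta
* part of the electrophile that has reacted at the end, beta
* what raising the equivalents of nucleophile from its lowest to its highest value here does to the part of the electrophile that has reacted (changes below 5 percentage points count as none) (no change / it falls / it rises)

- at the start none of free base is dissolved
- the earlier runs were read with a standard deviation of 1.5 percentage points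
- candidate steps: electrophile + nucleophile -> acid set free + product; nucleophile + acid set free <-> protonated nucleophile; acid set free + free base <-> salt of the base; nucleophile <-> dormant form; gas <-> free base

At two nucleophiles per product, the north-west charge allows 55.0% product. Yet that run gains 20% in its first 10.0 min and just 9 percentage points in the next 10.0 min, with product still at 29%.

I follow one nucleophile. It can meet electrophile, and then the acid set free takes a second nucleophile, or it can slip into dormant form. As a rough reckoning of my own, I let free nucleophile fade at one steady pace, although the electrophile in the north-west run has fallen to 71% by 20.0 min; on that assumption, product climbs to a ceiling by shrinking equal steps: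

fade, north-west = 0.0799 min⁻¹

ceiling, north-west = 36.4%

That ceiling is lower than the allowance. Dividing it by the equivalents gives the chance of reaching product, and the fade is two meeting paces plus the leak:

chance, north-west = 0.331

meeting pace, north-west = 0.0264 min⁻¹

leak = 0.0271 min⁻¹

The meeting pace goes with the electrophile charge and the leak does not, so in zeta and beta the pace is slower than the leak:

meeting pace, zeta and beta = 0.0176 min⁻¹

chance, zeta and beta = 0.283

This chance that a charged nucleophile ends in product, times the equivalents, gives my 31.1% for zeta and 62.2% for beta, since one fade lasts 16.1 min, shorter than 80 min.

The forecast, holding that “each product costs two nucleophiles”, gave 46% (40% to 56%) for zeta and 75% (66% to 86%) for beta, and for the trend: it rises. My two numbers are lower, with the same direction.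

The flasks give 35.5% in zeta and 60.4% in beta; for the trend, it rises, by 25 points.

    electrophile + nucleophile → acid set free + product (k = 0.0396 M⁻¹ min⁻¹)
    nucleophile + acid set free ⇌ protonated nucleophile, settled at all times (K = 98.0 M⁻¹)
    acid set free + free base ⇌ salt of the base (K = 8.10 M⁻¹, k = 1.25 M⁻¹ min⁻¹)
    nucleophile ⇌ dormant form (K = 25.9, k = 0.0226 min⁻¹)
    gas ⇌ free base, rate k5*(csat - [free base]) (kL = 0.139 min⁻¹)

The main reason for the 60.4% in beta, against 35.5% in the same run at the lower equivalents, is the difference in equivalents of nucleophile. At its end zeta keeps 6.1% of its nucleophile and 64% of its electrophile, so nucleophile is the limiting reagent. The loss to dormant form, together with the reading at 80 min, keeps zeta at 35.5%, where the same run without that loss stands at 50.5%. For a neighbouring flask, zeta with 1.90 equiv of nucleophile, the chance gives 53.7%, and that flask stands at 54.4%.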